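The route rests on closing the δ-lactone ring last, by joining the saturated carbon C4 to arene carbon C4a while the ester C1–O2–C3 is already in place. An (R)-configured 1-tosyloxyalkan-2-yl 2-bromo-6-hydroxybenzoate undergoes an intramolecular nickel-catalysed reductive cross-electrophile coupling, which in one operation forms the C4–C4a bond, closes the six-membered ring and delivers the target with its free C8 phenol. The step exploits the contiguous C8–OH, C8a–C1(=O) and C4a–Br pattern of the benzene ring: the bromide is activated by the ortho ester, and the C8–OH···O=C1 hydrogen bond holds O2 on the C4a side. C3 comes from (S)-glycidyl tosylate and is inverted by a Mitsunobu esterification.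

Key step: step 4

Remark: atom labels follow the 3,4-dihydroisochromen-1-one skeleton of the target (C1 carbonyl, O2, C3 stereocentre, C4, C4a to C8a, hydroxyl on C8); the internally hydrogen-bonded phenol is assumed to need no protection in steps 3 and 4.

Step 1
Reactants: 1 dec-1-yne; 2 1-bromo-4-chlorobutane
Product: 4 (E)-1-chlorotetradec-5-ene, via (E)-dec-1-enylzirconocene chloride 3 (not isolated)
Conditions: Cp2Zr(H)Cl (1.3 equiv), THF, rt; then 2 (1.0 equiv), Pd(acac)2 (2.5 mol%), LiBr (2 equiv), THF/NMP, 55 °C
Reagents that add atoms: none
Why: syn-hydrozirconation of the terminal alkyne puts zirconium on C1 and fixes the E geometry, and the palladium-catalysed Negishi-type coupling of the alkenylzirconocene with the primary bromide (the chloride stays inert) transfers the alkenyl group with retention.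

Step 2
Reactants: 4 (E)-1-chlorotetradec-5-ene; 5 (S)-glycidyl tosylate
Product: 7 (2S,8E)-2-hydroxyheptadec-8-en-1-yl 4-methylbenzenesulfonate, via (E)-tetradec-5-enylmagnesium chloride 6 (not isolated)
Conditions: Mg turnings (1.5 equiv), cat. I2, THF, reflux; then added to 5 (0.85 equiv) and CuI (10 mol%), THF, −40 to −20 °C; aq. NH4Cl
Reagents that add atoms: none
Why: copper-catalysed ring-opening of the epoxide by the Grignard reagent at the unsubstituted carbon, which at low temperature is faster than displacement of the primary tosylate, leaves the stereocentre untouched, so the S configuration of 5 is carried into 7.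

Step 3
Reactants: 7 (2S,8E)-2-hydroxyheptadec-8-en-1-yl 4-methylbenzenesulfonate; 8 2-bromo-6-hydroxybenzoic acid
Product: 9 (2R,8E)-1-(tosyloxy)heptadec-8-en-2-yl 2-bromo-6-hydroxybenzoate
Conditions: PPh3 (1.5 equiv), DIAD (1.5 equiv), THF, 0 °C to rt
Reagents that add atoms: none
Why: in this Mitsunobu esterification the carboxylate, far more acidic than the hydrogen-bonded phenol, displaces the alkoxyphosphonium group at C3 in an SN2 step that inverts the S carbinol to the R ester and, because the acid reacts as the nucleophile, is little hampered by its two ortho substituents.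

Step 4
Reactants: 9 (2R,8E)-1-(tosyloxy)heptadec-8-en-2-yl 2-bromo-6-hydroxybenzoate
Product: 11 (3R)-8-hydroxy-3-[(6E)-pentadec-6-en-1-yl]-3,4-dihydro-1H-isochromen-1-one, via primary iodide 10 (not isolated)
Conditions: NiBr2(dme) (20 mol%), 4,4'-di-tert-butyl-2,2'-bipyridine (24 mol%), NaI (0.5 equiv), Mn powder (3 equiv), DMA, 60 °C, 9 added by syringe pump over 12 h to a final 0.01 M
Reagents that add atoms: none
Why: Zerovalent nickel inserts into the C4a–Br bond, which the ortho ester activates, while iodide converts the primary tosylate at C4 into iodide 10; halogen abstraction by monovalent nickel gives the C4 radical, capture of this radical by the arylnickel centre of the same molecule gives a seven-membered aryl(alkyl) trivalent nickel ring, and reductive elimination forms the C4–C4a bond. The closest known reaction type is the nickel-catalysed reductive cross-electrophile coupling of aryl bromides with primary alkyl halides or sulfonates under iodide co-catalysis with Mn as the terminal reductant, used here within one molecule. The six-membered lactone ring closes by C(sp2)–C(sp3) reductive elimination from that nickelacycle, the tether being the ester C1–O2–C3 made in step 3. No stereocentre is formed, and C3, none of whose bonds is broken, keeps the R configuration set in step 3. The step needs ring closure to outrun intermolecular coupling, hydrodehalogenation and loss of the benzoate by β-elimination although the lactone-forming s-cis rotamer of the ester is the minor one; slow addition at high dilution with a high nickel loading (each aryl bromide is nickelated before its alkyl radical forms), the C8–OH···O=C1 hydrogen bond that keeps O2 on the C4a side, and the radical mode of C4 activation, which creates no long-lived alkylmetal β to the acyloxy group, are meant to secure this. Site selectivity between the two electrophiles is inherent, since zerovalent nickel adds only to the aryl bromide and the alkyl iodide reacts only by halogen abstraction.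

Compound list
1 | dec-1-yne | C#CCCCCCCCC | starting material
2 | 1-bromo-4-chlorobutane | ClCCCCBr | starting material
3 | (E)-dec-1-enylzirconocene chloride | CCCCCCCC/C=C/[Zr+2]Cl.c1cc[cH-]c1.c1cc[cH-]c1 | intermediate (not isolated)
4 | (E)-1-chlorotetradec-5-ene | CCCCCCCC/C=C/CCCCCl | intermediate
5 | (S)-glycidyl tosylate, (2S)-oxiran-2-ylmethyl 4-methylbenzenesulfonate | Cc1ccc(cc1)S(=O)(=O)OC[C@@H]1CO1 | starting material
6 | (E)-tetradec-5-enylmagnesium chloride | CCCCCCCC/C=C/CCCC[Mg]Cl | intermediate (not isolated)
7 | (2S,8E)-2-hydroxyheptadec-8-en-1-yl 4-methylbenzenesulfonate | CCCCCCCC/C=C/CCCCC[C@@H](COS(=O)(=O)c1ccc(C)cc1)O | intermediate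
8 | 2-bromo-6-hydroxybenzoic acid | OC(=O)c1c(O)cccc1Br | starting material
9 | (2R,8E)-1-(tosyloxy)heptadec-8-en-2-yl 2-bromo-6-hydroxybenzoate | CCCCCCCC/C=C/CCCCC[C@H](COS(=O)(=O)c1ccc(C)cc1)OC(=O)c1c(Br)cccc1O | intermediate
10 | (2R,8E)-1-iodoheptadec-8-en-2-yl 2-bromo-6-hydroxybenzoate | CCCCCCCC/C=C/CCCCC[C@H](CI)OC(=O)c1c(Br)cccc1O | intermediate (not isolated)
11 | (3R)-8-hydroxy-3-[(6E)-pentadec-6-en-1-yl]-3,4-dihydro-1H-isochromen-1-one | CCCCCCCC/C=C/CCCCC[C@@H]1Cc2cccc(O)c2C(=O)O1 | target

Total step count: 4. Longest linear sequence: 4 steps (1 → 4 → 7 → 9 → 11).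

Steps most likely to fail

Step 4. Ring closure may lose out to intermolecular aryl–alkyl coupling (oligomerisation) and to hydrodehalogenation, because the ester rarely adopts the s-cis rotamer that the closure needs. In that case the C4–C4a bond would be made between two molecules and the ring closed afterwards by lactonisation. The fallback sets out from Grignard reagent 6. Its copper-catalysed opening of commercial (R)-glycidyl tosylate (CuI, THF, −40 °C) should give (2R,8E)-2-hydroxyheptadec-8-en-1-yl 4-methylbenzenesulfonate F1. K2CO3 in MeOH should close this to (2R)-2-[(6E)-pentadec-6-en-1-yl]oxirane F2. Nickel-catalysed reductive coupling of F2 with commercial methyl 2-bromo-6-hydroxybenzoate under iodide co-catalysis (NiCl2(dme), 2,2'-bipyridine, NaI, Et3N·HCl, Zn, DMPU) runs through (2R,8E)-1-iodoheptadec-8-en-2-ol F3 and arylates the terminal carbon. It should give methyl 2-hydroxy-6-[(2R,8E)-2-hydroxyheptadec-8-en-1-yl]benzoate F4. Cat. TsOH in toluene then lactonises F4, and the fallback rejoins the route at 11.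

Step 3. The SN2 displacement at the carbinol carbon, flanked by the tosyloxymethyl group and attacked by a hindered carboxylate, may be too slow, so that elimination or O-alkylation of the phenol takes over. The ester would then be made with retention from the enantiomeric alcohol and a protected acid. The fallback sets out from Grignard reagent 6. Opening of (R)-glycidyl tosylate as above gives (2R,8E)-2-hydroxyheptadec-8-en-1-yl 4-methylbenzenesulfonate F5, the same compound as F1. Commercial 2-bromo-6-methoxybenzoic acid is converted with (COCl)2 and cat. DMF into 2-bromo-6-methoxybenzoyl chloride F6. This acylates F5 (Et3N, DMAP, CH2Cl2) to (2R,8E)-1-(tosyloxy)heptadec-8-en-2-yl 2-bromo-6-methoxybenzoate F7. The coupling of step 4 proceeds through (2R,8E)-1-iodoheptadec-8-en-2-yl 2-bromo-6-methoxybenzoate F8 and should give (3R)-8-methoxy-3-[(6E)-pentadec-6-en-1-yl]-3,4-dihydro-1H-isochromen-1-one F9. BCl3 (CH2Cl2, −78 to 0 °C) removes the methyl ether next to the lactone carbonyl, and the fallback rejoins the route at 11.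

Step 1. The alkyl–alkenyl coupling may stall through slow transmetalation or β-hydride elimination at the alkylpalladium stage. The polarity of the coupling would then be reversed. The fallback sets out from 1. Hydrozirconation as in step 1, followed by I2, should give (E)-1-iododec-1-ene F10. A Negishi coupling of F10 with commercial (4-chlorobutyl)zinc bromide (PdCl2(dppf), THF, rt to 50 °C) returns to the route at 4.

Further compounds
F1 | step 4 | (2R,8E)-2-hydroxyheptadec-8-en-1-yl 4-methylbenzenesulfonate | CCCCCCCC/C=C/CCCCC[C@H](COS(=O)(=O)c1ccc(C)cc1)O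
F2 | step 4 | (2R)-2-[(6E)-pentadec-6-en-1-yl]oxirane | CCCCCCCC/C=C/CCCCC[C@@H]1CO1
F3 | step 4 | (2R,8E)-1-iodoheptadec-8-en-2-ol | CCCCCCCC/C=C/CCCCC[C@@H](O)CI
F4 | step 4 | methyl 2-hydroxy-6-[(2R,8E)-2-hydroxyheptadec-8-en-1-yl]benzoate | CCCCCCCC/C=C/CCCCC[C@@H](O)Cc1cccc(O)c1C(=O)OC
F5 | step 3 | (2R,8E)-2-hydroxyheptadec-8-en-1-yl 4-methylbenzenesulfonate | CCCCCCCC/C=C/CCCCC[C@H](COS(=O)(=O)c1ccc(C)cc1)O
F6 | step 3 | 2-bromo-6-methoxybenzoyl chloride | COc1cccc(Br)c1C(Cl)=O
F7 | step 3 | (2R,8E)-1-(tosyloxy)heptadec-8-en-2-yl 2-bromo-6-methoxybenzoate | CCCCCCCC/C=C/CCCCC[C@H](COS(=O)(=O)c1ccc(C)cc1)OC(=O)c1c(Br)cccc1OC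
F8 | step 3 | (2R,8E)-1-iodoheptadec-8-en-2-yl 2-bromo-6-methoxybenzoate | CCCCCCCC/C=C/CCCCC[C@H](CI)OC(=O)c1c(Br)cccc1OC
F9 | step 3 | (3R)-8-methoxy-3-[(6E)-pentadec-6-en-1-yl]-3,4-dihydro-1H-isochromen-1-one | CCCCCCCC/C=C/CCCCC[C@@H]1Cc2cccc(OC)c2C(=O)O1
F10 | step 1 | (E)-1-iododec-1-ene | CCCCCCCC/C=C/I
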